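**Retrosynthetic overview**

1. Target 20 ⇐ Schenck ene reaction at the prenyl end of ether 19 (C6'–OOH, new C7'=C8'); 19 ⇐ Mitsunobu C1'–O(aryl) union of diol 15 with 4-hydroxy-5-methylcoumarin 18.
2. The strategy rests on the acyclic E-trisubstituted allylic alcohol C2'=C3'(CH3)–C4'H(OH) of the side chain. It is the 1,3-transposed form of a C2'–Se centre, so 15 ⇐ allylic selenide 12 by a selenoxide [2,3] shift (C4'–O made, C2'–Se lost, 2'S relayed to 4'S).
3. 12 ⇐ auxiliary-controlled α-selenenylation of the (3E)-3,7-dimethylocta-3,6-dienoyl imide 9, then reduction. 9 ⇐ acid 6 ⇐ alcohol 4 ⇐ but-3-yn-1-ol + prenyl chloride (carboalumination/Pd allylation fixes 3E).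
4. Rings: the side chain stays acyclic throughout. The only ring made is the pyranone ring (ring B) of coumarin 18, closed onto the benzene ring (ring A) of acetophenone 16 before the Mitsunobu step.

Key step: step 6

Remark: the side-chain carbons are numbered C1' (OCH2) to C8' (=CH2) in the coumarin ethers and C1 to C8 in the acyclic intermediates; these are the same atoms.

**Route**

Step 1
Reactants: 1 but-3-yn-1-ol; 2 1-chloro-3-methylbut-2-ene (prenyl chloride)
Product: 4 (3E)-3,7-dimethylocta-3,6-dien-1-ol, via alkenylalane 3 (not isolated)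
Conditions: Me3Al (3 equiv), Cp2ZrCl2 (0.25 equiv), CH2Cl2, 0 °C to rt; then 2, Pd(PPh3)4 (5 mol%), THF, rt; cold 1 M HCl
Reagents that add atoms: trimethylaluminium, C[Al](C)C
Why: Zirconium-catalysed Negishi carboalumination adds Me–Al across the alkyne in a cis fashion with Al on the terminal carbon, and alkenylalane 3 (carried as its aluminium alkoxide) then undergoes Pd-catalysed alkenyl–allyl cross-coupling with prenyl chloride at the unhindered CH2 terminus with retention of both alkene geometries, which fixes the 3E skipped diene.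

Step 2
Reactants: 4 (3E)-3,7-dimethylocta-3,6-dien-1-ol
Product: 6 (3E)-3,7-dimethylocta-3,6-dienoic acid, via aldehyde 5 (not isolated)
Conditions: TEMPO (2,2,6,6-tetramethylpiperidin-1-oxyl, 0.2 equiv), PhI(OAc)2 (2.2 equiv), MeCN/H2O 1:1, rt
Reagents that add atoms: water, O
Why: The oxoammonium-mediated TEMPO/PhI(OAc)2 oxidation takes the primary alcohol through aldehyde 5 and its hydrate to the acid under mild, nearly neutral conditions in which the two trisubstituted alkenes are not attacked and the C3=C4 bond is not expected to move into conjugation.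

Step 3
Reactants: 6 (3E)-3,7-dimethylocta-3,6-dienoic acid; 7 (4S)-4-benzyl-1,3-oxazolidin-2-one
Product: 9 (4S)-4-benzyl-3-[(3E)-3,7-dimethylocta-3,6-dienoyl]-1,3-oxazolidin-2-one, via mixed pivalic anhydride 8 (not isolated)
Conditions: PivCl, Et3N, THF, −20 °C; then LiCl, 7, −20 °C to rt
Reagents that add atoms: none
Why: N-Acylation of the Evans oxazolidinone through the pivaloyl mixed anhydride with LiCl/Et3N activation is the standard mild imide synthesis and is routinely used for β,γ-unsaturated acids without double-bond migration.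

Step 4
Reactants: 9 (4S)-4-benzyl-3-[(3E)-3,7-dimethylocta-3,6-dienoyl]-1,3-oxazolidin-2-one
Product: 11 (4S)-4-benzyl-3-[(2S,3E)-3,7-dimethyl-2-(phenylselanyl)octa-3,6-dienoyl]-1,3-oxazolidin-2-one, via sodium dienolate 10 (not isolated)
Conditions: NaN(SiMe3)2 (1.1 equiv), THF, −78 °C; enolate cannulated into PhSeCl (1.2 equiv), THF, −78 °C; AcOH quench; chromatography on Et3N-washed silica in the dark
Reagents that add atoms: benzeneselenenyl chloride, Cl[Se]c1ccccc1
Why: NaN(SiMe3)2 forms the chelated Z-sodium dienolate, which PhSeCl selenenylates at the α-carbon (the kinetic site of such dienolates) on the face away from the benzyl group (Evans auxiliary-controlled electrophilic α-functionalisation), so C2 is set as S, inverse addition keeps the more acidic product away from unreacted enolate, and any 2R epimer is removed as a diastereomer by chromatography.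

Step 5
Reactants: 11 (4S)-4-benzyl-3-[(2S,3E)-3,7-dimethyl-2-(phenylselanyl)octa-3,6-dienoyl]-1,3-oxazolidin-2-one
Product: 12 (2S,3E)-3,7-dimethyl-2-(phenylselanyl)octa-3,6-dien-1-ol
Conditions: LiBH4 (2 equiv), MeOH (1 equiv), Et2O, 0 °C; product kept cold and in the dark
Reagents that add atoms: none
Why: LiBH4 reductive cleavage of the N-acyloxazolidinone attacks the exocyclic carbonyl, gives the primary alcohol and frees the auxiliary, and at 0 °C it should touch neither the C–Se bond nor the alkenes nor the C2 configuration.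

Step 6
Reactants: 12 (2S,3E)-3,7-dimethyl-2-(phenylselanyl)octa-3,6-dien-1-ol
Product: 15 (2E,4S)-3,7-dimethylocta-2,6-diene-1,4-diol, via allylic selenoxide 13 (not isolated), via allylic selenenate 14 (not isolated)
Conditions: 30% aq. H2O2 (2.5 equiv), pyridine (2 equiv), CH2Cl2, 0 °C, dark
Reagents that add atoms: hydrogen peroxide, OO
Why: H2O2 oxidises the soft selenium of 12 far faster than either trisubstituted alkene, and allylic selenoxide 13 at once undergoes a concerted suprafacial [2,3]-sigmatropic shift through a five-membered envelope (O–Se–C2–C3=C4) to selenenate 14, whose O–Se bond is cleaved by water/pyridine while the excess H2O2 takes the selenenic acid on to PhSeO2H so that no electrophilic selenium is left to add to C6=C7. The closest known reaction type is the selenoxide–selenenate (seleno-Mislow–Evans) rearrangement of allylic selenides, which is established for making E-trisubstituted allylic alcohols. No ring is closed. The new C4 stereocentre is set by 1,3-chirality transfer from C2: with the 3E alkene and CH2OH in the pseudo-equatorial site of the envelope, oxygen is delivered to the C4 face that was syn to selenium, which translates 2S into 4S and at the same time gives the 2E alkene, whereas the pseudo-axial envelope (leading to the 2Z,4R isomer) is disfavoured by the clash of CH2OH with the phenylseleninyl side of the envelope. The step needs the rearrangement to outrun syn-elimination, which is secured because C3 carries no hydrogen, elimination towards the carbinol carbon C1 is intrinsically slow and the allylic [2,3] shift proceeds well below room temperature.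

Step 7
Reactants: 16 1-(2-hydroxy-6-methylphenyl)ethanone
Product: 18 4-hydroxy-5-methyl-2H-chromen-2-one, via β-keto ester 17 (not isolated)
Conditions: NaH (3.5 equiv), (EtO)2CO, toluene, 110 °C; then 2 M HCl
Reagents that add atoms: diethyl carbonate, CCOC(=O)OCC
Why: Claisen-type acylation of the ketone enolate with diethyl carbonate followed by lactonisation of β-keto ester 17 onto the phenol is the standard 4-hydroxycoumarin synthesis from 2-hydroxyacetophenones and closes the pyranone ring with the methyl group at C5.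

Step 8
Reactants: 15 (2E,4S)-3,7-dimethylocta-2,6-diene-1,4-diol; 18 4-hydroxy-5-methyl-2H-chromen-2-one
Product: 19 4-{[(2E,4S)-4-hydroxy-3,7-dimethylocta-2,6-dien-1-yl]oxy}-5-methyl-2H-chromen-2-one
Conditions: PPh3 (1.1 equiv), diisopropyl azodicarboxylate (1.1 equiv), THF, 0 °C to rt
Reagents that add atoms: none
Why: In this Mitsunobu etherification the acidic 4-hydroxycoumarin is O-alkylated by the oxyphosphonium ion of the primary allylic alcohol, which forms much faster than that of the hindered secondary C4' hydroxyl, the 2E geometry rules out cyclisation of the 1,4-diol, and C4' is not involved so its S configuration is kept.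

Step 9
Reactants: 19 4-{[(2E,4S)-4-hydroxy-3,7-dimethylocta-2,6-dien-1-yl]oxy}-5-methyl-2H-chromen-2-one
Product: 20 4-{[(2E,4S,6S)-6-hydroperoxy-4-hydroxy-3,7-dimethylocta-2,7-dien-1-yl]oxy}-5-methyl-2H-chromen-2-one
Conditions: O2, 5,10,15,20-tetraphenylporphyrin (1 mol%), CH2Cl2, white LED light, 0 °C, stopped before full conversion; silica chromatography, then preparative HPLC
Reagents that add atoms: dioxygen, O=O
Why: In this Schenck ene reaction singlet oxygen attacks the electron-rich C6'=C7' alkene in preference to the C2'=C3' alkene, which is deactivated by its two allylic C–O bonds, and abstraction of a C8' hydrogen places the hydroperoxide on C6' with the new C7'=C8' bond; the remote C4' centre gives no useful facial bias, so C6' is not controlled and the 4'S,6'S isomer is separated by HPLC from its 6'R epimer and from the C7' tertiary hydroperoxide regioisomer and assigned by reducing a sample to the 4',6'-anti diol and analysing its acetonide by 13C NMR.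

**Compound list**

1 | but-3-yn-1-ol | C#CCCO | starting material
2 | 1-chloro-3-methylbut-2-ene | CC(C)=CCCl | starting material
3 | dimethyl{(1E)-4-[(dimethylalumanyl)oxy]-2-methylbut-1-en-1-yl}alumane | C[Al](C)/C=C(C)/CCO[Al](C)C | intermediate
4 | (3E)-3,7-dimethylocta-3,6-dien-1-ol | CC(C)=CC/C=C(C)/CCO | intermediate
5 | (3E)-3,7-dimethylocta-3,6-dienal | CC(C)=CC/C=C(C)/CC=O | intermediate
6 | (3E)-3,7-dimethylocta-3,6-dienoic acid | CC(C)=CC/C=C(C)/CC(=O)O | intermediate
7 | (4S)-4-benzyl-1,3-oxazolidin-2-one | O=C1N[C@@H](Cc2ccccc2)CO1 | starting material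
8 | (3E)-3,7-dimethylocta-3,6-dienoic 2,2-dimethylpropanoic anhydride | CC(C)=CC/C=C(C)/CC(=O)OC(=O)C(C)(C)C | intermediate
9 | (4S)-4-benzyl-3-[(3E)-3,7-dimethylocta-3,6-dienoyl]-1,3-oxazolidin-2-one | CC(C)=CC/C=C(C)/CC(=O)N1[C@@H](Cc2ccccc2)COC1=O | intermediate
10 | sodium (1Z,3E)-1-[(4S)-4-benzyl-2-oxo-1,3-oxazolidin-3-yl]-3,7-dimethylocta-1,3,6-trien-1-olate | CC(C)=CC/C=C(C)/C=C(\[O-])N1[C@@H](Cc2ccccc2)COC1=O.[Na+] | intermediate
11 | (4S)-4-benzyl-3-[(2S,3E)-3,7-dimethyl-2-(phenylselanyl)octa-3,6-dienoyl]-1,3-oxazolidin-2-one | CC(C)=CC/C=C(C)/[C@H]([Se]c1ccccc1)C(=O)N1[C@@H](Cc2ccccc2)COC1=O | intermediate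
12 | (2S,3E)-3,7-dimethyl-2-(phenylselanyl)octa-3,6-dien-1-ol | CC(C)=CC/C=C(C)/[C@H]([Se]c1ccccc1)CO | intermediate
13 | (2S,3E)-3,7-dimethyl-2-(benzeneseleninyl)octa-3,6-dien-1-ol (both configurations at Se) | CC(C)=CC/C=C(C)/[C@H]([Se](=O)c1ccccc1)CO | intermediate
14 | (2E,4S)-3,7-dimethyl-4-[(phenylselanyl)oxy]octa-2,6-dien-1-ol | CC(C)=CC[C@H](O[Se]c1ccccc1)/C(C)=C/CO | intermediate
15 | (2E,4S)-3,7-dimethylocta-2,6-diene-1,4-diol | CC(C)=CC[C@H](O)/C(C)=C/CO | intermediate
16 | 1-(2-hydroxy-6-methylphenyl)ethanone | CC(=O)c1c(C)cccc1O | starting material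
17 | ethyl 3-(2-hydroxy-6-methylphenyl)-3-oxopropanoate | CCOC(=O)CC(=O)c1c(C)cccc1O | intermediate
18 | 4-hydroxy-5-methyl-2H-chromen-2-one | Cc1cccc2oc(=O)cc(O)c12 | intermediate
19 | 4-{[(2E,4S)-4-hydroxy-3,7-dimethylocta-2,6-dien-1-yl]oxy}-5-methyl-2H-chromen-2-one | CC(C)=CC[C@H](O)/C(C)=C/COc1cc(=O)oc2cccc(C)c12 | intermediate
20 | 4-{[(2E,4S,6S)-6-hydroperoxy-4-hydroxy-3,7-dimethylocta-2,7-dien-1-yl]oxy}-5-methyl-2H-chromen-2-one | C=C(C)[C@H](C[C@H](O)/C(C)=C/COc1cc(=O)oc2cccc(C)c12)OO | target

**Step count and risks**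

Total step count: 9. Longest linear sequence: 8 steps (1, 2, 3, 4, 5, 6, 8, 9); step 7 is the convergent branch.

Steps most likely to fail:

Step 9. What may go wrong: hydrogen abstraction from C5' instead of C8' (giving the tertiary C7' hydroperoxide) and attack on both faces of C6'=C7' without bias, so that the 6'S isomer is a minor part of the product and hard to separate. The fallback sets out from 19 and returns at 20; it sets C6' by reagent control and brings in the O–O group by substitution.
- Silylation of 19 (TBSCl, imidazole, DMF) would give 4-{[(2E,4S)-4-[(tert-butyldimethylsilyl)oxy]-3,7-dimethylocta-2,6-dien-1-yl]oxy}-5-methyl-2H-chromen-2-one F1.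
- Shi epoxidation of the electron-rich C6'=C7' alkene with the D-fructose-derived ketone 1,2:4,5-di-O-isopropylidene-β-D-erythro-2,3-hexodiulo-2,6-pyranose (KHSO5, K2CO3, MeCN/dimethoxymethane/H2O, 0 °C) would give the (6'R)-6',7'-epoxide 4-{[(2E,4S)-4-[(tert-butyldimethylsilyl)oxy]-5-[(2R)-3,3-dimethyloxiran-2-yl]-3-methylpent-2-en-1-yl]oxy}-5-methyl-2H-chromen-2-one F2.
- Diethylaluminium 2,2,6,6-tetramethylpiperidide (toluene, 0 °C) isomerises the epoxide by removing a methyl proton, leaving the C6'–O bond intact, to the (6'R)-allylic alcohol 4-{[(2E,4S,6R)-4-[(tert-butyldimethylsilyl)oxy]-6-hydroxy-3,7-dimethylocta-2,7-dien-1-yl]oxy}-5-methyl-2H-chromen-2-one F3.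
- Mesylation (MsCl, Et3N, CH2Cl2, −60 °C) gives the (6'R)-6'-methanesulfonate of this alcohol F4.
- Perhydrolysis of the sulfonate with anhydrous ethereal H2O2 at low temperature, a substitution expected to run with inversion (ionisation or allylic transposition would erode it), would give 4-{[(2E,4S,6S)-4-[(tert-butyldimethylsilyl)oxy]-6-hydroperoxy-3,7-dimethylocta-2,7-dien-1-yl]oxy}-5-methyl-2H-chromen-2-one F5.
- HF·pyridine (THF, 0 °C) then frees 20.

Step 4. What may go wrong: proton transfer from the more acidic product to unreacted enolate (double selenenylation), epimerisation at C2, and 1,3-migration of selenium into conjugation with the imide while 11 is isolated. The fallback sets out from 4 and returns at 12; it replaces the stoichiometric enolate by enamine catalysis.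
- Dess–Martin periodinane (NaHCO3, CH2Cl2, 0 °C) gives aldehyde 5, here taken on crude.
- (S)-2-{Bis[3,5-bis(trifluoromethyl)phenyl](trimethylsilyloxy)methyl}pyrrolidine (10 mol%), 4-nitrobenzoic acid (10 mol%) and N-(phenylseleno)phthalimide in toluene at 0 °C would give (2S,3E)-3,7-dimethyl-2-(phenylselanyl)octa-3,6-dienal F6; the silyl ether group shields one face of the E-enamine, which leads to 2S.
- NaBH4/MeOH added to the same flask reduces F6 at once to 12.
- Enamine α-selenenylation with reduction in the same flask is established for saturated aldehydes. With 5 the enamine is a dienamine, which should react at its α-carbon; the α- versus γ-selectivity would have to be checked. The sequence avoids both the strong base and the isolation of an α-seleno carbonyl compound.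

Step 6. What may go wrong: 1,3-shift of selenium in 12 before oxidation (loss of the C2 configuration), leakage through the pseudo-axial envelope (2Z,4R isomer), and attack of electrophilic selenium or peracid species on C6=C7. The fallback sets out from 4 and returns at 15; it places the C4 oxygen by epoxidation and opens the epoxide by elimination, with no sigmatropic step.
- Hydroxyl-directed asymmetric epoxidation of the homoallylic alcohol (VO(OiPr)3, the C2-symmetric bishydroxamic acid ligand derived from trans-cyclohexane-1,2-diamine in the enantiomeric series that gives the 3S,4S epoxide, cumene hydroperoxide, toluene, rt) leaves C6=C7 alone and would give 2-[(2S,3S)-2-methyl-3-(3-methylbut-2-en-1-yl)oxiran-2-yl]ethan-1-ol F7.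
- Dess–Martin oxidation (NaHCO3, CH2Cl2, 0 °C) gives 2-[(2S,3S)-2-methyl-3-(3-methylbut-2-en-1-yl)oxiran-2-yl]acetaldehyde F8.
- Et3N opens F8 by E1cB elimination to (2E,4S)-4-hydroxy-3,7-dimethylocta-2,6-dienal F9. The C4–O bond is not broken, so 4S comes from the epoxide, and the larger C4 branch should turn away from the formyl group to give the 2E enal.
- Luche reduction (NaBH4, CeCl3·7H2O, MeOH, −40 °C) returns to 15.

**Further compounds**

F1 | step 9 | 4-{[(2E,4S)-4-[(tert-butyldimethylsilyl)oxy]-3,7-dimethylocta-2,6-dien-1-yl]oxy}-5-methyl-2H-chromen-2-one | CC(C)=CC[C@H](O[Si](C)(C)C(C)(C)C)/C(C)=C/COc1cc(=O)oc2cccc(C)c12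
F2 | step 9 | 4-{[(2E,4S)-4-[(tert-butyldimethylsilyl)oxy]-5-[(2R)-3,3-dimethyloxiran-2-yl]-3-methylpent-2-en-1-yl]oxy}-5-methyl-2H-chromen-2-one | CC1(C)O[C@@H]1C[C@H](O[Si](C)(C)C(C)(C)C)/C(C)=C/COc1cc(=O)oc2cccc(C)c12
F3 | step 9 | 4-{[(2E,4S,6R)-4-[(tert-butyldimethylsilyl)oxy]-6-hydroxy-3,7-dimethylocta-2,7-dien-1-yl]oxy}-5-methyl-2H-chromen-2-one | C=C(C)[C@@H](C[C@H](O[Si](C)(C)C(C)(C)C)/C(C)=C/COc1cc(=O)oc2cccc(C)c12)O
F4 | step 9 | (3R,5S,6E)-5-[(tert-butyldimethylsilyl)oxy]-2,6-dimethyl-8-[(5-methyl-2-oxo-2H-chromen-4-yl)oxy]octa-1,6-dien-3-yl methanesulfonate | C=C(C)[C@@H](C[C@H](O[Si](C)(C)C(C)(C)C)/C(C)=C/COc1cc(=O)oc2cccc(C)c12)OS(C)(=O)=O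
F5 | step 9 | 4-{[(2E,4S,6S)-4-[(tert-butyldimethylsilyl)oxy]-6-hydroperoxy-3,7-dimethylocta-2,7-dien-1-yl]oxy}-5-methyl-2H-chromen-2-one | C=C(C)[C@H](C[C@H](O[Si](C)(C)C(C)(C)C)/C(C)=C/COc1cc(=O)oc2cccc(C)c12)OO
F6 | step 4 | (2S,3E)-3,7-dimethyl-2-(phenylselanyl)octa-3,6-dienal | CC(C)=CC/C=C(C)/[C@H]([Se]c1ccccc1)C=O
F7 | step 6 | 2-[(2S,3S)-2-methyl-3-(3-methylbut-2-en-1-yl)oxiran-2-yl]ethan-1-ol | OCC[C@]1(C)O[C@H]1CC=C(C)C
F8 | step 6 | 2-[(2S,3S)-2-methyl-3-(3-methylbut-2-en-1-yl)oxiran-2-yl]acetaldehyde | O=CC[C@]1(C)O[C@H]1CC=C(C)C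
F9 | step 6 | (2E,4S)-4-hydroxy-3,7-dimethylocta-2,6-dienal | CC(C)=CC[C@H](O)/C(C)=C/C=O
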